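**Retrosynthetic overview**

1. The target is robinetinidol-(4α→8)-dihydrorobinetin. Last disconnections: global hydrogenolysis, then the interflavanyl bond C4 (upper unit)–C8 (lower unit), made from a ring A p-quinone methide of benzyl-protected robinetinidol and the 7-phenoxide of tri-O-benzyl-(+)-dihydrorobinetin (rings D, E, F taken intact from the natural dihydroflavonol).
2. Upper unit: ring C is closed by making the aryl ether bond O1–C8a on a para-alkylphenol: singlet-oxygen dearomatisation to the p-quinol, oxa-Michael addition of the C2 hydroxyl to C8a, dehydrative rearomatisation (a formal meta C–H etherification).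
3. Enabling feature: in ring A the C7 hydroxyl is para to C4a, and C8a is the carbon ortho to the C4–C3–C2 chain. Ring A + C4 + C3 + C2 is therefore the skeleton of L-tyrosine (Cα = C3, S), and dearomatising that phenol turns C8a into an enone β-carbon that the oxygen on C2 reaches through a six-membered ring.
4. Cyclisation precursor: L-tyrosine → (S)-hydroxy acid (retention) → Weinreb amide → aryl ketone with the ring B aryllithium → chelation-controlled reduction (sets C2, anti to C3).
5. Ring order: rings D/E/F and ring B are bought, ring A comes from tyrosine, ring C is formed in the key step; C4 activation and union of the two units follow.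

Key step: step 9

Remark: 5-bromo-1,2,3-tris(benzyloxy)benzene and (2R,3R)-dihydrorobinetin are assumed to be commercial. Flavan numbering is used throughout; the upper unit has rings A, B, C and the lower unit rings D, E, F.

**Step 1**
Reactants: 1 L-tyrosine
Product: 2 (S)-2-hydroxy-3-(4-hydroxyphenyl)propanoic acid
Conditions: NaNO2, 1 M H2SO4 (aq), 0 °C → rt
Reagents that add atoms: water, O
Why: Diazotisation with carboxylate participation (α-lactone, double inversion) should give net retention, so Cα of L-tyrosine becomes the (S)-carbinol that will be C3.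

**Step 2**
Reactants: 2 (S)-2-hydroxy-3-(4-hydroxyphenyl)propanoic acid
Product: 3 methyl (S)-2-hydroxy-3-(4-hydroxyphenyl)propanoate
Conditions: MeOH, H2SO4 (cat.), reflux
Reagents that add atoms: methanol, CO
Why: Fischer esterification, which does not touch the α-stereocentre.

**Step 3**
Reactants: 3 methyl (S)-2-hydroxy-3-(4-hydroxyphenyl)propanoate
Product: 4 methyl (S)-2-hydroxy-3-[4-(triisopropylsilyloxy)phenyl]propanoate
Conditions: TIPSCl (1.05 equiv), imidazole, DMF, 0 °C
Reagents that add atoms: triisopropylsilyl chloride, CC(C)[Si](Cl)(C(C)C)C(C)C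
Why: Silylation with the bulky chloride should take the phenol selectively over the hindered, deactivated α-hydroxy ester alcohol.

**Step 4**
Reactants: 4 methyl (S)-2-hydroxy-3-[4-(triisopropylsilyloxy)phenyl]propanoate
Product: 5 methyl (S)-2-(benzyloxy)-3-[4-(triisopropylsilyloxy)phenyl]propanoate
Conditions: BnBr, Ag2O, n-Bu4NI (cat.), CH2Cl2, rt, dark
Reagents that add atoms: benzyl bromide, BrCc1ccccc1
Why: Silver-oxide-mediated Williamson benzylation is non-basic enough to leave the α-stereocentre and the aryl silyl ether untouched.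

**Step 5**
Reactants: 5 methyl (S)-2-(benzyloxy)-3-[4-(triisopropylsilyloxy)phenyl]propanoate
Product: 6 (S)-2-(benzyloxy)-N-methoxy-N-methyl-3-[4-(triisopropylsilyloxy)phenyl]propanamide
Conditions: MeNHOMe·HCl, i-PrMgCl, THF, −20 → 0 °C
Reagents that add atoms: N,O-dimethylhydroxylamine hydrochloride, CNOC.Cl
Why: Direct aminolysis of the ester by the magnesium amide (Weinreb amide formation) is fast at low temperature and should not epimerise the α-alkoxy centre.

**Step 6**
Reactants: 6 (S)-2-(benzyloxy)-N-methoxy-N-methyl-3-[4-(triisopropylsilyloxy)phenyl]propanamide; 7 5-bromo-1,2,3-tris(benzyloxy)benzene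
Product: 9 (S)-2-(benzyloxy)-1-[3,4,5-tris(benzyloxy)phenyl]-3-[4-(triisopropylsilyloxy)phenyl]propan-1-one, via aryllithium 8 (not isolated)
Conditions: 7, n-BuLi, THF, −78 °C; then 6, −78 → −40 °C; aq NH4Cl
Reagents that add atoms: none
Why: Bromine–lithium exchange followed by Weinreb ketone synthesis; the chelated tetrahedral intermediate prevents over-addition and the low temperature avoids enolisation of the α-alkoxy centre.

**Step 7**
Reactants: 9 (S)-2-(benzyloxy)-1-[3,4,5-tris(benzyloxy)phenyl]-3-[4-(triisopropylsilyloxy)phenyl]propan-1-one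
Product: 10 (1R,2S)-2-(benzyloxy)-1-[3,4,5-tris(benzyloxy)phenyl]-3-[4-(triisopropylsilyloxy)phenyl]propan-1-ol
Conditions: Zn(BH4)2, Et2O, −30 → 0 °C
Reagents that add atoms: none
Why: Chelation-controlled (Cram chelate) reduction: zinc bridges the ketone and α-benzyloxy oxygens and hydride arrives from the face of the small α-hydrogen, which should give the 1,2-anti alcohol, i.e. (R) at the future C2 and the 2,3-trans relationship.

**Step 8**
Reactants: 10 (1R,2S)-2-(benzyloxy)-1-[3,4,5-tris(benzyloxy)phenyl]-3-[4-(triisopropylsilyloxy)phenyl]propan-1-ol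
Product: 11 4-[(2S,3R)-2-(benzyloxy)-3-hydroxy-3-[3,4,5-tris(benzyloxy)phenyl]propyl]phenol
Conditions: n-Bu4NF, THF, 0 °C; aq NH4Cl
Reagents that add atoms: none
Why: Fluoride cleavage of the aryl silyl ether frees the one phenol needed for dearomatisation and leaves the benzyl ethers alone.

**Step 9**
Reactants: 11 4-[(2S,3R)-2-(benzyloxy)-3-hydroxy-3-[3,4,5-tris(benzyloxy)phenyl]propyl]phenol
Product: 15 (2R,3S)-3-(benzyloxy)-2-[3,4,5-tris(benzyloxy)phenyl]chroman-7-ol, via peroxyquinol 12 (not isolated), via quinol 13 (not isolated), via bicyclic hydroxy enone 14 (not isolated)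
Conditions: O2 (1 atm), methylene blue (3,7-bis(dimethylamino)phenothiazin-5-ium chloride, 2 mol %), red LEDs, Cs2CO3 (0.2 equiv), MeCN, −20 °C; Ar purge, Me2S (3 equiv), −20 °C → rt; then camphorsulfonic acid (0.6 equiv), 40 °C
Reagents that add atoms: none
Why: Proposed new method: dye-sensitised singlet oxygen adds to the para position of the phenolate of 11 to give the 4-hydroperoxycyclohexa-2,5-dienone 12, which Me2S reduces to p-quinol 13; in 13 the carbon ortho to the side chain (the future C8a) has become an enone β-carbon, so the C2 hydroxyl closes ring C by base-catalysed oxa-Michael addition, forming the O1–C8a bond (14), and acid then removes the C4a hydroxyl as water (ionisation of the dienol to an arenium ion, loss of the C8a proton) to rearomatise ring A. The closest known reaction types are the singlet-oxygen/oxa-Michael conversion of 4-(hydroxyalkyl)phenols into bicyclic quinol ethers (tyrosol to rengyolone-type products) and the dearomatisation–Michael–rearomatisation sequence that turns para-substituted phenols into meta-functionalised phenols; their merger into a chroman-forming, formally dehydrogenative meta C–H etherification is what is new. Ring C closes in the 6-exo-trig mode. No stereocentre of 15 is created here: C2 and C3 are carried over from 11, the transient centres at C4a and C8a are erased on aromatisation, and because the two ortho carbons of the para-substituted ring are equivalent, both diastereomeric adducts should converge on 15. The step needs chemoselectivity for one arene and six- over five-membered closure; the first is secured because ring A carries the only free phenol (all other oxygens are benzyl ethers, inert to singlet oxygen), the second because O3 is benzylated, leaving the C2 hydroxyl as the only nucleophile.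

**Step 10**
Reactants: 15 (2R,3S)-3-(benzyloxy)-2-[3,4,5-tris(benzyloxy)phenyl]chroman-7-ol
Product: 16 triisopropyl{[(2R,3S)-3-(benzyloxy)-2-[3,4,5-tris(benzyloxy)phenyl]chroman-7-yl]oxy}silane
Conditions: TIPSCl, imidazole, DMF, rt
Reagents that add atoms: triisopropylsilyl chloride, CC(C)[Si](Cl)(C(C)C)C(C)C
Why: Standard phenol silylation; the silyl ether keeps ring A electron-rich for C4 oxidation and later serves as the fluoride trigger.

**Step 11**
Reactants: 16 triisopropyl{[(2R,3S)-3-(benzyloxy)-2-[3,4,5-tris(benzyloxy)phenyl]chroman-7-yl]oxy}silane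
Product: 17 3-(benzyloxy)-2-[3,4,5-tris(benzyloxy)phenyl]-7-(triisopropylsilyloxy)chroman-4-yl acetate (C2 and C3 as in 16; C4 epimer mixture)
Conditions: DDQ (1.5 equiv), AcOH (10 equiv), CH2Cl2, 0 °C → rt
Reagents that add atoms: acetic acid, CC(=O)O
Why: DDQ benzylic oxidation at C4 (hydride abstraction giving a cation stabilised by the para silyloxy group and ortho O1, trapped by acetic acid) is the established way to activate C4 of protected flavan-3-ols; the C4 configuration is irrelevant because it is erased in step 15.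

**Step 12**
Reactants: 18 (2R,3R)-dihydrorobinetin [(2R,3R)-3,7-dihydroxy-2-(3,4,5-trihydroxyphenyl)chroman-4-one]
Product: 19 (2R,3R)-3-hydroxy-7-(methoxymethoxy)-2-(3,4,5-trihydroxyphenyl)chroman-4-one
Conditions: MOMCl (1.05 equiv), K2CO3 (1.0 equiv), acetone, 0 °C, Ar
Reagents that add atoms: chloromethyl methyl ether, COCCl
Why: With one equivalent of base only the most acidic phenol (C7–OH, para to the carbonyl) is ionised, so Williamson alkylation should be selective for O7.

**Step 13**
Reactants: 19 (2R,3R)-3-hydroxy-7-(methoxymethoxy)-2-(3,4,5-trihydroxyphenyl)chroman-4-one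
Product: 20 (2R,3R)-3-hydroxy-7-(methoxymethoxy)-2-[3,4,5-tris(benzyloxy)phenyl]chroman-4-one
Conditions: BnBr (3.3 equiv), K2CO3, DMF, rt, Ar
Reagents that add atoms: benzyl bromide, BrCc1ccccc1
Why: Williamson benzylation of the three ring E phenols; carbonate does not alkylate the secondary C3 alcohol, and exclusion of air prevents oxidation to the flavonol.

**Step 14**
Reactants: 20 (2R,3R)-3-hydroxy-7-(methoxymethoxy)-2-[3,4,5-tris(benzyloxy)phenyl]chroman-4-one
Product: 21 (2R,3R)-3,7-dihydroxy-2-[3,4,5-tris(benzyloxy)phenyl]chroman-4-one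
Conditions: HCl (cat.), MeOH–THF, 45 °C
Reagents that add atoms: none
Why: Acid-catalysed acetal exchange removes the aryl methoxymethyl ether; the dihydroflavonol and the benzyl ethers are acid-stable.

**Step 15**
Reactants: 17 3-(benzyloxy)-2-[3,4,5-tris(benzyloxy)phenyl]-7-(triisopropylsilyloxy)chroman-4-yl acetate; 21 (2R,3R)-3,7-dihydroxy-2-[3,4,5-tris(benzyloxy)phenyl]chroman-4-one
Product: 23 (2R,3R)-3,7-dihydroxy-8-[(2R,3S,4S)-3-(benzyloxy)-7-hydroxy-2-[3,4,5-tris(benzyloxy)phenyl]chroman-4-yl]-2-[3,4,5-tris(benzyloxy)phenyl]chroman-4-one, via quinone methide 22 (not isolated)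
Conditions: 21 (3 equiv), K2CO3 (1.5 equiv), DMF, −20 °C; 17, then n-Bu4NF (1.1 equiv, slow addition), −20 → 0 °C; aq NH4Cl
Reagents that add atoms: none
Why: Fluoride desilylation and 1,6-elimination of acetate should give the ring A p-quinone methide 22 (the electrophile of base-mediated interflavanyl bond formation), which the buffered phenoxide of 21 attacks through the carbon between O1 and O7 of ring D (C8, the site of C-alkylation of 7-hydroxychromanone phenoxides under basic conditions, whereas acid-mediated Friedel–Crafts substitution would favour C6), O-alkylation being reversible, and attack anti to the C3 benzyloxy group sets C4 as 3,4-trans (4α, S).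

**Step 16**
Reactants: 23 (2R,3R)-3,7-dihydroxy-8-[(2R,3S,4S)-3-(benzyloxy)-7-hydroxy-2-[3,4,5-tris(benzyloxy)phenyl]chroman-4-yl]-2-[3,4,5-tris(benzyloxy)phenyl]chroman-4-one
Product: 24 (2R,3R)-3,7-dihydroxy-8-[(2R,3S,4S)-3,7-dihydroxy-2-(3,4,5-trihydroxyphenyl)chroman-4-yl]-2-(3,4,5-trihydroxyphenyl)chroman-4-one
Conditions: H2 (1 atm), Pd(OH)2/C, THF–MeOH, rt, Ar work-up
Reagents that add atoms: none
Why: Hydrogenolysis of the seven benzyl ethers under neutral conditions should leave the aryl ketone, the interflavanyl bond and all five stereocentres untouched.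

**Compound list**

1 | L-tyrosine | N[C@@H](Cc1ccc(O)cc1)C(=O)O | starting material
2 | (S)-2-hydroxy-3-(4-hydroxyphenyl)propanoic acid | O[C@@H](Cc1ccc(O)cc1)C(=O)O | intermediate
3 | methyl (S)-2-hydroxy-3-(4-hydroxyphenyl)propanoate | O[C@@H](Cc1ccc(O)cc1)C(=O)OC | intermediate
4 | methyl (S)-2-hydroxy-3-[4-(triisopropylsilyloxy)phenyl]propanoate | O[C@@H](Cc1ccc(O[Si](C(C)C)(C(C)C)C(C)C)cc1)C(=O)OC | intermediate
5 | methyl (S)-2-(benzyloxy)-3-[4-(triisopropylsilyloxy)phenyl]propanoate | c1ccccc1CO[C@@H](Cc2ccc(O[Si](C(C)C)(C(C)C)C(C)C)cc2)C(=O)OC | intermediate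
6 | (S)-2-(benzyloxy)-N-methoxy-N-methyl-3-[4-(triisopropylsilyloxy)phenyl]propanamide | c1ccccc1CO[C@@H](Cc2ccc(O[Si](C(C)C)(C(C)C)C(C)C)cc2)C(=O)N(C)OC | intermediate
7 | 5-bromo-1,2,3-tris(benzyloxy)benzene | Brc1cc(OCc2ccccc2)c(OCc2ccccc2)c(OCc2ccccc2)c1 | starting material
8 | 3,4,5-tris(benzyloxy)phenyllithium | [Li]c1cc(OCc2ccccc2)c(OCc2ccccc2)c(OCc2ccccc2)c1 | intermediate (not isolated)
9 | (S)-2-(benzyloxy)-1-[3,4,5-tris(benzyloxy)phenyl]-3-[4-(triisopropylsilyloxy)phenyl]propan-1-one | c1ccccc1CO[C@@H](Cc2ccc(O[Si](C(C)C)(C(C)C)C(C)C)cc2)C(=O)c3cc(OCc4ccccc4)c(OCc4ccccc4)c(OCc4ccccc4)c3 | intermediate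
10 | (1R,2S)-2-(benzyloxy)-1-[3,4,5-tris(benzyloxy)phenyl]-3-[4-(triisopropylsilyloxy)phenyl]propan-1-ol | c1ccccc1CO[C@@H](Cc2ccc(O[Si](C(C)C)(C(C)C)C(C)C)cc2)[C@H](O)c3cc(OCc4ccccc4)c(OCc4ccccc4)c(OCc4ccccc4)c3 | intermediate
11 | 4-[(2S,3R)-2-(benzyloxy)-3-hydroxy-3-[3,4,5-tris(benzyloxy)phenyl]propyl]phenol | c1ccccc1CO[C@@H](Cc2ccc(O)cc2)[C@H](O)c3cc(OCc4ccccc4)c(OCc4ccccc4)c(OCc4ccccc4)c3 | intermediate
12 | 4-[(2S,3R)-2-(benzyloxy)-3-hydroxy-3-[3,4,5-tris(benzyloxy)phenyl]propyl]-4-hydroperoxycyclohexa-2,5-dien-1-one | c1ccccc1CO[C@@H](CC2(OO)C=CC(=O)C=C2)[C@H](O)c3cc(OCc4ccccc4)c(OCc4ccccc4)c(OCc4ccccc4)c3 | intermediate (not isolated)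
13 | 4-[(2S,3R)-2-(benzyloxy)-3-hydroxy-3-[3,4,5-tris(benzyloxy)phenyl]propyl]-4-hydroxycyclohexa-2,5-dien-1-one | c1ccccc1CO[C@@H](CC2(O)C=CC(=O)C=C2)[C@H](O)c3cc(OCc4ccccc4)c(OCc4ccccc4)c(OCc4ccccc4)c3 | intermediate (not isolated)
14 | (2R,3S)-3-(benzyloxy)-4a-hydroxy-2-[3,4,5-tris(benzyloxy)phenyl]-3,4,4a,8a-tetrahydro-2H-chromen-7(8H)-one (cis-fused; both C4a/C8a diastereomers) | O=C1C=CC2(O)C[C@H](OCc3ccccc3)[C@@H](c3cc(OCc4ccccc4)c(OCc4ccccc4)c(OCc4ccccc4)c3)OC2C1 | intermediate (not isolated)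
15 | (2R,3S)-3-(benzyloxy)-2-[3,4,5-tris(benzyloxy)phenyl]chroman-7-ol | Oc1ccc2C[C@H](OCc3ccccc3)[C@@H](c3cc(OCc4ccccc4)c(OCc4ccccc4)c(OCc4ccccc4)c3)Oc2c1 | intermediate
16 | triisopropyl{[(2R,3S)-3-(benzyloxy)-2-[3,4,5-tris(benzyloxy)phenyl]chroman-7-yl]oxy}silane | CC(C)[Si](Oc1ccc2C[C@H](OCc3ccccc3)[C@@H](c3cc(OCc4ccccc4)c(OCc4ccccc4)c(OCc4ccccc4)c3)Oc2c1)(C(C)C)C(C)C | intermediate
17 | 3-(benzyloxy)-2-[3,4,5-tris(benzyloxy)phenyl]-7-(triisopropylsilyloxy)chroman-4-yl acetate (C2 and C3 as in 16; C4 epimer mixture) | CC(C)[Si](Oc1ccc2C(OC(C)=O)[C@H](OCc3ccccc3)[C@@H](c3cc(OCc4ccccc4)c(OCc4ccccc4)c(OCc4ccccc4)c3)Oc2c1)(C(C)C)C(C)C | intermediate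
18 | (2R,3R)-dihydrorobinetin | O=C1c2ccc(O)cc2O[C@H](c2cc(O)c(O)c(O)c2)[C@H]1O | starting material
19 | (2R,3R)-3-hydroxy-7-(methoxymethoxy)-2-(3,4,5-trihydroxyphenyl)chroman-4-one | O=C1c2ccc(OCOC)cc2O[C@H](c2cc(O)c(O)c(O)c2)[C@H]1O | intermediate
20 | (2R,3R)-3-hydroxy-7-(methoxymethoxy)-2-[3,4,5-tris(benzyloxy)phenyl]chroman-4-one | O=C1c2ccc(OCOC)cc2O[C@H](c2cc(OCc3ccccc3)c(OCc3ccccc3)c(OCc3ccccc3)c2)[C@H]1O | intermediate
21 | (2R,3R)-3,7-dihydroxy-2-[3,4,5-tris(benzyloxy)phenyl]chroman-4-one | O=C1c2ccc(O)cc2O[C@H](c2cc(OCc3ccccc3)c(OCc3ccccc3)c(OCc3ccccc3)c2)[C@H]1O | intermediate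
22 | (2R,3S)-3-(benzyloxy)-2-[3,4,5-tris(benzyloxy)phenyl]-2,3-dihydro-7H-chromen-7-one (ring A p-quinone methide) | O=C1C=CC2=C[C@H](OCc3ccccc3)[C@@H](c3cc(OCc4ccccc4)c(OCc4ccccc4)c(OCc4ccccc4)c3)OC2=C1 | intermediate (not isolated)
23 | (2R,3R)-3,7-dihydroxy-8-[(2R,3S,4S)-3-(benzyloxy)-7-hydroxy-2-[3,4,5-tris(benzyloxy)phenyl]chroman-4-yl]-2-[3,4,5-tris(benzyloxy)phenyl]chroman-4-one | O=C1c2ccc(O)c([C@@H]3c4ccc(O)cc4O[C@H](c4cc(OCc5ccccc5)c(OCc5ccccc5)c(OCc5ccccc5)c4)[C@H]3OCc3ccccc3)c2O[C@H](c2cc(OCc3ccccc3)c(OCc3ccccc3)c(OCc3ccccc3)c2)[C@H]1O | intermediate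
24 | (2R,3R)-3,7-dihydroxy-8-[(2R,3S,4S)-3,7-dihydroxy-2-(3,4,5-trihydroxyphenyl)chroman-4-yl]-2-(3,4,5-trihydroxyphenyl)chroman-4-one | O=C1c2ccc(O)c([C@@H]3c4ccc(O)cc4O[C@H](c4cc(O)c(O)c(O)c4)[C@H]3O)c2O[C@H](c2cc(O)c(O)c(O)c2)[C@H]1O | target

**Totals**

Total step count: 16. Longest linear sequence: 13 steps (steps 1–11, 15 and 16, from L-tyrosine); the lower unit is a three-step branch (steps 12–14).

**Steps most likely to fail**

1. Step 9 (bears the label). The oxa-Michael closure may lag behind consumption of the hydroperoxide or quinol by other pathways, and the acid stage may ionise the benzylic C2–O bond faster than it dehydrates C4a, so that rearomatisation does not deliver the chroman. The fallback uses known chemistry and closes the same O1–C8a bond by palladium-catalysed intramolecular aryl etherification. It sets out from 7 (through aryllithium 8) and comes back to the route at 16, replacing steps 1–10. Commercial 3-bromo-4-methylphenol would be silylated (TIPSCl, imidazole) to (3-bromo-4-methylphenoxy)triisopropylsilane F1 and brominated at the benzylic position (N-bromosuccinimide, azobisisobutyronitrile cat., PhCF3, 80 °C) to [3-bromo-4-(bromomethyl)phenoxy]triisopropylsilane F2. Evans alkylation of the sodium enolate (NaN(SiMe3)2, THF, −78 °C) of commercial (R)-4-benzyl-3-(benzyloxyacetyl)oxazolidin-2-one with F2, on the face opposite the auxiliary benzyl group, should give (R)-4-benzyl-3-[(S)-2-(benzyloxy)-3-[2-bromo-4-(triisopropylsilyloxy)phenyl]propanoyl]oxazolidin-2-one F3. Transamination (MeNHOMe·HCl, AlMe3, CH2Cl2) gives (S)-2-(benzyloxy)-3-[2-bromo-4-(triisopropylsilyloxy)phenyl]-N-methoxy-N-methylpropanamide F4. Addition of aryllithium 8 at −78 °C gives (S)-2-(benzyloxy)-3-[2-bromo-4-(triisopropylsilyloxy)phenyl]-1-[3,4,5-tris(benzyloxy)phenyl]propan-1-one F5. Chelation-controlled reduction with Zn(BH4)2, as in step 7, gives (1R,2S)-2-(benzyloxy)-3-[2-bromo-4-(triisopropylsilyloxy)phenyl]-1-[3,4,5-tris(benzyloxy)phenyl]propan-1-ol F6. Cyclisation of F6 with Pd(OAc)2, 2-(di-tert-butylphosphino)-1,1'-binaphthyl and Cs2CO3 in toluene at 70 °C (oxidative addition of the aryl bromide to zerovalent palladium, alkoxide exchange, C–O reductive elimination with retention at C2) should give 16.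

2. Step 15. Phenoxide C-alkylation may divide between C8 and C6 of ring D, and the liberated ring A phenol of the product may add to further quinone methide (oligomerisation). The fallback controls regiochemistry with a blocking group instead of innate selectivity; it sets out from 21 and comes back at 24. Neutral electrophilic bromination of 21 (N-bromosuccinimide, 1.0 equiv, MeCN, −20 °C), which should go para to O1, gives (2R,3R)-6-bromo-3,7-dihydroxy-2-[3,4,5-tris(benzyloxy)phenyl]chroman-4-one F7. Union of F7 with 17 under the conditions of step 15 can then only occur at C8 and gives (2R,3R)-6-bromo-3,7-dihydroxy-8-[(2R,3S,4S)-3-(benzyloxy)-7-hydroxy-2-[3,4,5-tris(benzyloxy)phenyl]chroman-4-yl]-2-[3,4,5-tris(benzyloxy)phenyl]chroman-4-one F8. Hydrogenolysis of F8 (H2, Pd(OH)2/C, Et3N, THF–MeOH) removes the benzyl groups and the C–Br bond in one operation to give 24.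

3. Step 11. Hydride abstraction may continue to the C4 ketone or compete at C2 next to the electron-rich ring B, and the acidic hydroquinone by-product may erode the silyl ether. The fallback replaces benzylic C–H oxidation by two-electron oxidation of the phenol; it sets out from 15 and comes back at 23. Free phenol 15 would be oxidised with Ag2O (2 equiv, CH2Cl2–DMF, 0 °C) in the presence of 21 (3 equiv) and K2CO3 (1.5 equiv), generating quinone methide 22 directly from the para-alkylphenol and trapping it as in step 15; steps 10 and 11 are bypassed and no new compound is made.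

**Further compounds**

F1 | step 9 | (3-bromo-4-methylphenoxy)triisopropylsilane | Cc1ccc(O[Si](C(C)C)(C(C)C)C(C)C)cc1Br
F2 | step 9 | [3-bromo-4-(bromomethyl)phenoxy]triisopropylsilane | BrCc1ccc(O[Si](C(C)C)(C(C)C)C(C)C)cc1Br
F3 | step 9 | (R)-4-benzyl-3-[(S)-2-(benzyloxy)-3-[2-bromo-4-(triisopropylsilyloxy)phenyl]propanoyl]oxazolidin-2-one | c1ccccc1CO[C@@H](Cc2ccc(O[Si](C(C)C)(C(C)C)C(C)C)cc2Br)C(=O)N3[C@H](Cc4ccccc4)COC3=O
F4 | step 9 | (S)-2-(benzyloxy)-3-[2-bromo-4-(triisopropylsilyloxy)phenyl]-N-methoxy-N-methylpropanamide | c1ccccc1CO[C@@H](Cc2ccc(O[Si](C(C)C)(C(C)C)C(C)C)cc2Br)C(=O)N(C)OC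
F5 | step 9 | (S)-2-(benzyloxy)-3-[2-bromo-4-(triisopropylsilyloxy)phenyl]-1-[3,4,5-tris(benzyloxy)phenyl]propan-1-one | c1ccccc1CO[C@@H](Cc2ccc(O[Si](C(C)C)(C(C)C)C(C)C)cc2Br)C(=O)c3cc(OCc4ccccc4)c(OCc4ccccc4)c(OCc4ccccc4)c3
F6 | step 9 | (1R,2S)-2-(benzyloxy)-3-[2-bromo-4-(triisopropylsilyloxy)phenyl]-1-[3,4,5-tris(benzyloxy)phenyl]propan-1-ol | c1ccccc1CO[C@@H](Cc2ccc(O[Si](C(C)C)(C(C)C)C(C)C)cc2Br)[C@H](O)c3cc(OCc4ccccc4)c(OCc4ccccc4)c(OCc4ccccc4)c3
F7 | step 15 | (2R,3R)-6-bromo-3,7-dihydroxy-2-[3,4,5-tris(benzyloxy)phenyl]chroman-4-one | O=C1c2cc(Br)c(O)cc2O[C@H](c2cc(OCc3ccccc3)c(OCc3ccccc3)c(OCc3ccccc3)c2)[C@H]1O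
F8 | step 15 | (2R,3R)-6-bromo-3,7-dihydroxy-8-[(2R,3S,4S)-3-(benzyloxy)-7-hydroxy-2-[3,4,5-tris(benzyloxy)phenyl]chroman-4-yl]-2-[3,4,5-tris(benzyloxy)phenyl]chroman-4-one | O=C1c2cc(Br)c(O)c([C@@H]3c4ccc(O)cc4O[C@H](c4cc(OCc5ccccc5)c(OCc5ccccc5)c(OCc5ccccc5)c4)[C@H]3OCc3ccccc3)c2O[C@H](c2cc(OCc3ccccc3)c(OCc3ccccc3)c(OCc3ccccc3)c2)[C@H]1O
F0 | step 11 | none | none
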